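**Retrosynthetic overview**

1. Numbering follows the halimane skeleton: ring A = C1–C5 + C10, ring B = C5–C10, chain C11–C16 on C9. The 7-acetate goes back to the 6,7-cis-diol, made by OsO4 dihydroxylation of the C6=C7 bond of a ring-B diene (C5=C10, C6=C7).
2. Key disconnection: the C4–C5 bond of ring A, the last ring closed, by a Pd-catalysed reductive 6-exo Heck cyclisation of a monocyclic C5-iodo C6-enol triflate, followed in the same flask by hydrogenolysis of the triflate.
3. Enabling feature: C4 is a quaternary carbon with two methyl groups, bonded to the sp2 carbon C5 of the tetrasubstituted C5=C10 bond, next to oxygen-bearing C6. One methyl can therefore be hidden as the CH2 of a C4=CH2 alkene (carbopalladation leaves an alkylpalladium without β-hydrogen, which is reduced to CH3), and C5 can carry iodine through the C10/C6 carbonyl chemistry.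
4. Ring B comes first and is the cyclohexanone ring of (R)-pulegone (source of C8). The isopropylidene group blocks C5 while C9 is alkylated twice (side chain, then methyl) and is then cut off by retro-aldol C–C cleavage. Dehydrogenation, α-iodination, Grignard addition at C10 and oxidative 1,3-transposition place the C1–C4 chain on C10, iodine on C5 and oxygen on C6.
5. The C11–C16 chain with the C13 carbinol comes from (S)-linalool by ozonolysis and decarboxylative iodination. Ring order: ring B (from pulegone), then ring A (step 12).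

Key step: step 12

Assumption: (S)-(+)-linalool of high enantiomeric purity and 5-bromo-2-methylpent-1-ene are taken as commercial; the linalool carbinol centre becomes C13 unchanged.

**Route**

Step 1
Reactants: 1 (S)-(+)-linalool
Product: 2 (3S)-3,7-dimethyl-3-[(triethylsilyl)oxy]octa-1,6-diene
Conditions: Et3SiOTf, 2,6-lutidine, CH2Cl2, −78 → 0 °C
Reagents that add atoms: triethylsilyl trifluoromethanesulfonate, CC[Si](CC)(CC)OS(=O)(=O)C(F)(F)F
Why: Silylation of the hindered tertiary allylic alcohol with a silyl triflate and a hindered pyridine base is standard protecting-group chemistry that leaves the carbinol stereocentre (the future C13) untouched and shields it and the neighbouring vinyl group in the oxidative and basic steps that follow.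

Step 2
Reactants: 2 (3S)-3,7-dimethyl-3-[(triethylsilyl)oxy]octa-1,6-diene
Product: 4 (4S)-4-methyl-4-[(triethylsilyl)oxy]hex-5-enoic acid, via aldehyde 3 (not isolated)
Conditions: O3, CH2Cl2/MeOH, −78 °C (Sudan Red 7B as end-point indicator); Me2S, −78 → 23 °C; then NaClO2, NaH2PO4, 2-methylbut-2-ene, t-BuOH/H2O, 0 → 23 °C
Reagents that add atoms: ozone, [O-][O+]=O; sodium chlorite, [Na+].[O-]Cl=O
Why: Ozone should attack the electron-rich trisubstituted alkene much faster than the vinyl group, which is deactivated by the allylic silyloxy group and shielded by the quaternary carbon (chemoselective ozonolysis with reductive work-up), and Pinnick oxidation of the crude aldehyde gives the acid without touching alkene or silyl ether.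

Step 3
Reactants: 4 (4S)-4-methyl-4-[(triethylsilyl)oxy]hex-5-enoic acid
Product: 6 (3S)-5-iodo-3-methyl-3-[(triethylsilyl)oxy]pent-1-ene, via Barton ester 5 (not isolated)
Conditions: N-hydroxypyridine-2-thione, DCC, DMAP (cat.), CH2Cl2, 0 → 23 °C, dark; then CHI3, hν (tungsten lamp), 23 °C
Reagents that add atoms: iodoform, IC(I)I
Why: In this Barton decarboxylative iodination the thiohydroxamate ester fragments under visible light to a primary alkyl radical that abstracts iodine from iodoform, which shortens the chain by one carbon to the five-carbon electrophile, while the radical cannot cyclise onto the vinyl group (only 4-exo or 5-endo modes are open) and the stereocentre is not involved.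

Step 4
Reactants: 7 (R)-(+)-pulegone; 6 (3S)-5-iodo-3-methyl-3-[(triethylsilyl)oxy]pent-1-ene
Product: 8 (2S,3R)-3-methyl-2-{(3S)-3-methyl-3-[(triethylsilyl)oxy]pent-4-en-1-yl}-6-(propan-2-ylidene)cyclohexan-1-one
Conditions: LiN(iPr)2, THF, −78 °C; then 6, DMPU, −78 → −30 °C
Reagents that add atoms: none
Why: Kinetic deprotonation of the enone at the α′-methylene (the future C9; the other α-carbon is blocked by the isopropylidene group) and SN2 alkylation of the cross-conjugated lithium enolate by the primary iodide should put the chain anti to the neighbouring ring methyl, a configuration that is erased again in step 5.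

Step 5
Reactants: 8 (2S,3R)-3-methyl-2-{(3S)-3-methyl-3-[(triethylsilyl)oxy]pent-4-en-1-yl}-6-(propan-2-ylidene)cyclohexan-1-one
Product: 9 (2R,3R)-2,3-dimethyl-2-{(3S)-3-methyl-3-[(triethylsilyl)oxy]pent-4-en-1-yl}-6-(propan-2-ylidene)cyclohexan-1-one
Conditions: LiN(iPr)2, THF, −78 → −30 °C; MeI, DMPU, −78 → 0 °C
Reagents that add atoms: iodomethane, CI
Why: A second α′-deprotonation gives the tetrasubstituted enolate, in which the C8 methyl is pseudoaxial to avoid allylic strain, so methyl iodide should attack the opposite face (stereoelectronically controlled enolate alkylation) and set the quaternary stereocentre C9 with the new methyl trans and the side chain cis to the C8 methyl.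

Step 6
Reactants: 9 (2R,3R)-2,3-dimethyl-2-{(3S)-3-methyl-3-[(triethylsilyl)oxy]pent-4-en-1-yl}-6-(propan-2-ylidene)cyclohexan-1-one
Product: 10 (2R,3R)-2,3-dimethyl-2-{(3S)-3-methyl-3-[(triethylsilyl)oxy]pent-4-en-1-yl}cyclohexan-1-one
Conditions: KOH, EtOH/H2O, reflux (acetone distilled off)
Reagents that add atoms: none
Why: Retro-aldol cleavage (conjugate addition of hydroxide to the isopropylidene carbon, then C–C fragmentation with loss of acetone) removes the blocking group, and both stereocentres survive because C9 is quaternary and C8 is not enolisable.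

Step 7
Reactants: 10 (2R,3R)-2,3-dimethyl-2-{(3S)-3-methyl-3-[(triethylsilyl)oxy]pent-4-en-1-yl}cyclohexan-1-one
Product: 11 (5R,6R)-5,6-dimethyl-6-{(3S)-3-methyl-3-[(triethylsilyl)oxy]pent-4-en-1-yl}cyclohex-2-en-1-one
Conditions: IBX (2-iodoxybenzoic acid, limited excess), DMSO, 65 °C
Reagents that add atoms: none
Why: IBX-mediated α,β-dehydrogenation of the ketone should give a single enone because only the C5 side carries α-hydrogens (C9 is quaternary).

Step 8
Reactants: 11 (5R,6R)-5,6-dimethyl-6-{(3S)-3-methyl-3-[(triethylsilyl)oxy]pent-4-en-1-yl}cyclohex-2-en-1-one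
Product: 12 (5R,6R)-2-iodo-5,6-dimethyl-6-{(3S)-3-methyl-3-[(triethylsilyl)oxy]pent-4-en-1-yl}cyclohex-2-en-1-one
Conditions: I2, pyridine, CH2Cl2, 0 → 23 °C
Reagents that add atoms: iodine, II
Why: Pyridine-promoted α-iodination of the enone (conjugate addition of pyridine, iodination of the enolate at C5, elimination; a Baylis–Hillman-type sequence) is reliable for β-unsubstituted cyclohexenones and should leave the deactivated vinyl group alone.

Step 9
Reactants: 12 (5R,6R)-2-iodo-5,6-dimethyl-6-{(3S)-3-methyl-3-[(triethylsilyl)oxy]pent-4-en-1-yl}cyclohex-2-en-1-one; 13 5-bromo-2-methylpent-1-ene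
Product: 15 (5R,6R)-2-iodo-5,6-dimethyl-1-(4-methylpent-4-en-1-yl)-6-{(3S)-3-methyl-3-[(triethylsilyl)oxy]pent-4-en-1-yl}cyclohex-2-en-1-ol (both C1 carbinol epimers), via Grignard reagent 14 (not isolated)
Conditions: 13, Mg, THF, 40 °C; CeCl3, THF, −78 °C; then 12, −78 °C; aq. NH4Cl
Reagents that add atoms: none
Why: Organocerium (Grignard/CeCl3) 1,2-addition to the hindered, non-enolisable carbonyl C10 attaches the future C1–C4 unit with its 1,1-disubstituted alkene without conjugate addition or metal–iodine exchange, and the configuration of the new carbinol carbon is irrelevant because it becomes sp2 in step 10.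

Step 10
Reactants: 15 (5R,6R)-2-iodo-5,6-dimethyl-1-(4-methylpent-4-en-1-yl)-6-{(3S)-3-methyl-3-[(triethylsilyl)oxy]pent-4-en-1-yl}cyclohex-2-en-1-ol
Product: 16 (4R,5R)-2-iodo-4,5-dimethyl-3-(4-methylpent-4-en-1-yl)-4-{(3S)-3-methyl-3-[(triethylsilyl)oxy]pent-4-en-1-yl}cyclohex-2-en-1-one
Conditions: [C5H5NH][CrO3Cl] (pyridinium chlorochromate), powdered 4 Å molecular sieves, CH2Cl2, 23 °C
Reagents that add atoms: pyridinium chlorochromate, [O-][Cr](=O)(=O)Cl.c1cc[nH+]cc1
Why: In this Dauben–Babler oxidative 1,3-transposition the tertiary allylic chromate ester shifts to C6 and is oxidised to the ketone, which moves the double bond to C5=C10 and the oxygen to C6, while the silyl ether keeps the second tertiary allylic alcohol in the side chain from reacting the same way.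

Step 11
Reactants: 16 (4R,5R)-2-iodo-4,5-dimethyl-3-(4-methylpent-4-en-1-yl)-4-{(3S)-3-methyl-3-[(triethylsilyl)oxy]pent-4-en-1-yl}cyclohex-2-en-1-one
Product: 17 (3R,4R)-6-iodo-3,4-dimethyl-5-(4-methylpent-4-en-1-yl)-4-{(3S)-3-methyl-3-[(triethylsilyl)oxy]pent-4-en-1-yl}cyclohexa-1,5-dien-1-yl trifluoromethanesulfonate
Conditions: KN(SiMe3)2, THF, −78 °C; PhNTf2, −78 → 0 °C
Reagents that add atoms: N-phenylbis(trifluoromethanesulfonimide), O=S(=O)(N(c1ccccc1)S(=O)(=O)C(F)(F)F)C(F)(F)F
Why: Kinetic deprotonation at the α′-methylene C7 (faster than γ-deprotonation at C1) and O-sulfonylation (enol triflate formation) turn the C6 carbonyl into a leaving group and install the C6=C7 double bond needed for the later dihydroxylation.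

Step 12
Reactants: 17 (3R,4R)-6-iodo-3,4-dimethyl-5-(4-methylpent-4-en-1-yl)-4-{(3S)-3-methyl-3-[(triethylsilyl)oxy]pent-4-en-1-yl}cyclohexa-1,5-dien-1-yl trifluoromethanesulfonate
Product: 19 (5R,6R)-1,1,5,6-tetramethyl-5-{(3S)-3-methyl-3-[(triethylsilyl)oxy]pent-4-en-1-yl}-1,2,3,4,5,6-hexahydronaphthalene, via bicyclic dienyl triflate 18 (not isolated)
Conditions: Pd(OAc)2 (10 mol %), PPh3 (30 mol %), HCO2Na (1.2 equiv), Et4NCl, DMF, 70 °C; then HCO2H, Et3N, 70 °C
Reagents that add atoms: none
Why: Zerovalent palladium, formed from Pd(OAc)2 and PPh3, inserts into the C5–I bond (faster than into the C6–OTf bond), the alkenylpalladium adds syn across the tethered 1,1-disubstituted alkene so that C5 bonds to the internal carbon C4, and the resulting neopentyl-type alkylpalladium, which has no β-hydrogen because C4 is now quaternary, exchanges iodide for formate, loses CO2 and reductively eliminates a C–H bond, turning the former exocyclic CH2 into the second methyl on C4; in the second stage the same catalyst inserts into the C6–OTf bond of 18 and formate-derived hydride replaces the triflate. The closest known reaction types are the intramolecular reductive Heck reaction (carbopalladation with formate capture) that makes all-carbon quaternary centres from 1,1-disubstituted alkenes, and the palladium/formate hydrogenolysis of enol triflates. Ring A is closed by 6-exo-trig carbopalladation, which forms the C4–C5 bond. No new stereocentre arises, since C4 carries two identical methyl groups, and C8, C9 and C13 are not touched. The step needs exo closure to the six-membered ring rather than 7-endo closure or attack on the side-chain vinyl group (a 7-exo path), carbopalladation before hydride capture, and C–I before C–O insertion; these are secured by the three-carbon tether between C10 and C4, by the higher reactivity of the alkenyl iodide, by keeping formate scarce in the first stage (sparingly soluble HCO2Na) and by the silyl ether that shields the vinyl group. The tetrasubstituted C5=C10 bond is kept because palladium is never placed on a carbon that has β-hydrogens.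

Step 13
Reactants: 19 (5R,6R)-1,1,5,6-tetramethyl-5-{(3S)-3-methyl-3-[(triethylsilyl)oxy]pent-4-en-1-yl}-1,2,3,4,5,6-hexahydronaphthalene
Product: 20 (1S,2R,3S,4R)-3,4,8,8-tetramethyl-4-{(3S)-3-methyl-3-[(triethylsilyl)oxy]pent-4-en-1-yl}-1,2,3,4,5,6,7,8-octahydronaphthalene-1,2-diol
Conditions: OsO4 (5 mol %), N-methylmorpholine N-oxide (1.1 equiv), acetone/H2O, 0 °C
Reagents that add atoms: osmium tetroxide, O=[Os](=O)(=O)=O; N-methylmorpholine N-oxide, C[N+]1([O-])CCOCC1; water, O
Why: Catalytic OsO4 dihydroxylation (syn [3+2] addition) should occur at the disubstituted, conjugated C6=C7 bond rather than at the C5=C10 bond (flanked by two quaternary carbons) or the vinyl group (neopentyl-type and deactivated by the allylic silyl ether), and from the ring face anti to the C8 methyl and the C9 side chain, which sets C6 and C7 together as the cis-diol trans to the C8 methyl.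

Step 14
Reactants: 20 (1S,2R,3S,4R)-3,4,8,8-tetramethyl-4-{(3S)-3-methyl-3-[(triethylsilyl)oxy]pent-4-en-1-yl}-1,2,3,4,5,6,7,8-octahydronaphthalene-1,2-diol
Product: 21 (1S,2R,3S,4R)-4-[(3S)-3-hydroxy-3-methylpent-4-en-1-yl]-3,4,8,8-tetramethyl-1,2,3,4,5,6,7,8-octahydronaphthalene-1,2-diol
Conditions: HF·pyridine, pyridine, THF, 0 → 23 °C
Reagents that add atoms: none
Why: Fluoride cleavage of the tertiary triethylsilyl ether under buffered, weakly acidic conditions (silyl ether deprotection) should free the C13 alcohol without ionising the allylic alcohols.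

Step 15
Reactants: 21 (1S,2R,3S,4R)-4-[(3S)-3-hydroxy-3-methylpent-4-en-1-yl]-3,4,8,8-tetramethyl-1,2,3,4,5,6,7,8-octahydronaphthalene-1,2-diol
Product: 22 (1S,2R,3S,4R)-1-hydroxy-4-[(3S)-3-hydroxy-3-methylpent-4-en-1-yl]-3,4,8,8-tetramethyl-1,2,3,4,5,6,7,8-octahydronaphthalen-2-yl acetate (target)
Conditions: AcCl (1.05 equiv), 2,4,6-collidine, CH2Cl2, −78 → −40 °C
Reagents that add atoms: acetyl chloride, CC(=O)Cl
Why: Kinetically controlled acylation at low temperature should select the equatorial C7 hydroxyl over the pseudoaxial allylic C6 hydroxyl, which is crowded by the C4 methyls, and over the tertiary C13 hydroxyl (selective esterification of the less hindered alcohol of a cis-1,2-diol), with no stereocentre affected.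

**Compound list**

1 | (S)-(+)-linalool, (3S)-3,7-dimethylocta-1,6-dien-3-ol | C=C[C@@](C)(O)CCC=C(C)C | starting material
2 | (3S)-3,7-dimethyl-3-[(triethylsilyl)oxy]octa-1,6-diene | C=C[C@@](C)(O[Si](CC)(CC)CC)CCC=C(C)C | intermediate
3 | (4S)-4-methyl-4-[(triethylsilyl)oxy]hex-5-enal | C=C[C@@](C)(O[Si](CC)(CC)CC)CCC=O | intermediate
4 | (4S)-4-methyl-4-[(triethylsilyl)oxy]hex-5-enoic acid | C=C[C@@](C)(O[Si](CC)(CC)CC)CCC(=O)O | intermediate
5 | 2-thioxopyridin-1(2H)-yl (4S)-4-methyl-4-[(triethylsilyl)oxy]hex-5-enoate (Barton ester) | C=C[C@@](C)(O[Si](CC)(CC)CC)CCC(=O)On1ccccc1=S | intermediate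
6 | (3S)-5-iodo-3-methyl-3-[(triethylsilyl)oxy]pent-1-ene | C=C[C@@](C)(O[Si](CC)(CC)CC)CCI | intermediate
7 | (R)-(+)-pulegone, (5R)-5-methyl-2-(propan-2-ylidene)cyclohexan-1-one | C[C@@H]1CCC(=C(C)C)C(=O)C1 | starting material
8 | (2S,3R)-3-methyl-2-{(3S)-3-methyl-3-[(triethylsilyl)oxy]pent-4-en-1-yl}-6-(propan-2-ylidene)cyclohexan-1-one | C=C[C@@](C)(O[Si](CC)(CC)CC)CC[C@@H]1C(=O)C(=C(C)C)CC[C@H]1C | intermediate
9 | (2R,3R)-2,3-dimethyl-2-{(3S)-3-methyl-3-[(triethylsilyl)oxy]pent-4-en-1-yl}-6-(propan-2-ylidene)cyclohexan-1-one | C=C[C@@](C)(O[Si](CC)(CC)CC)CC[C@@]1(C)C(=O)C(=C(C)C)CC[C@H]1C | intermediate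
10 | (2R,3R)-2,3-dimethyl-2-{(3S)-3-methyl-3-[(triethylsilyl)oxy]pent-4-en-1-yl}cyclohexan-1-one | C=C[C@@](C)(O[Si](CC)(CC)CC)CC[C@@]1(C)C(=O)CCC[C@H]1C | intermediate
11 | (5R,6R)-5,6-dimethyl-6-{(3S)-3-methyl-3-[(triethylsilyl)oxy]pent-4-en-1-yl}cyclohex-2-en-1-one | C=C[C@@](C)(O[Si](CC)(CC)CC)CC[C@@]1(C)C(=O)C=CC[C@H]1C | intermediate
12 | (5R,6R)-2-iodo-5,6-dimethyl-6-{(3S)-3-methyl-3-[(triethylsilyl)oxy]pent-4-en-1-yl}cyclohex-2-en-1-one | C=C[C@@](C)(O[Si](CC)(CC)CC)CC[C@@]1(C)C(=O)C(I)=CC[C@H]1C | intermediate
13 | 5-bromo-2-methylpent-1-ene | C=C(C)CCCBr | starting material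
14 | (4-methylpent-4-en-1-yl)magnesium bromide | C=C(C)CCC[Mg]Br | intermediate
15 | (5R,6R)-2-iodo-5,6-dimethyl-1-(4-methylpent-4-en-1-yl)-6-{(3S)-3-methyl-3-[(triethylsilyl)oxy]pent-4-en-1-yl}cyclohex-2-en-1-ol (C1 carbinol epimers, centre left open) | C=C[C@@](C)(O[Si](CC)(CC)CC)CC[C@@]1(C)C(O)(CCCC(C)=C)C(I)=CC[C@H]1C | intermediate
16 | (4R,5R)-2-iodo-4,5-dimethyl-3-(4-methylpent-4-en-1-yl)-4-{(3S)-3-methyl-3-[(triethylsilyl)oxy]pent-4-en-1-yl}cyclohex-2-en-1-one | C=C[C@@](C)(O[Si](CC)(CC)CC)CC[C@@]1(C)C(CCCC(C)=C)=C(I)C(=O)C[C@H]1C | intermediate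
17 | (3R,4R)-6-iodo-3,4-dimethyl-5-(4-methylpent-4-en-1-yl)-4-{(3S)-3-methyl-3-[(triethylsilyl)oxy]pent-4-en-1-yl}cyclohexa-1,5-dien-1-yl trifluoromethanesulfonate | C=C[C@@](C)(O[Si](CC)(CC)CC)CC[C@@]1(C)C(CCCC(C)=C)=C(I)C(OS(=O)(=O)C(F)(F)F)=C[C@H]1C | intermediate
18 | (3R,4R)-3,4,8,8-tetramethyl-4-{(3S)-3-methyl-3-[(triethylsilyl)oxy]pent-4-en-1-yl}-3,4,5,6,7,8-hexahydronaphthalen-1-yl trifluoromethanesulfonate | C=C[C@@](C)(O[Si](CC)(CC)CC)CC[C@@]1(C)C2=C(C(OS(=O)(=O)C(F)(F)F)=C[C@H]1C)C(C)(C)CCC2 | intermediate
19 | (5R,6R)-1,1,5,6-tetramethyl-5-{(3S)-3-methyl-3-[(triethylsilyl)oxy]pent-4-en-1-yl}-1,2,3,4,5,6-hexahydronaphthalene | C=C[C@@](C)(O[Si](CC)(CC)CC)CC[C@@]1(C)C2=C(C=C[C@H]1C)C(C)(C)CCC2 | intermediate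
20 | (1S,2R,3S,4R)-3,4,8,8-tetramethyl-4-{(3S)-3-methyl-3-[(triethylsilyl)oxy]pent-4-en-1-yl}-1,2,3,4,5,6,7,8-octahydronaphthalene-1,2-diol | C=C[C@@](C)(O[Si](CC)(CC)CC)CC[C@@]1(C)C2=C([C@H](O)[C@H](O)[C@H]1C)C(C)(C)CCC2 | intermediate
21 | (1S,2R,3S,4R)-4-[(3S)-3-hydroxy-3-methylpent-4-en-1-yl]-3,4,8,8-tetramethyl-1,2,3,4,5,6,7,8-octahydronaphthalene-1,2-diol | C=C[C@@](C)(O)CC[C@@]1(C)C2=C([C@H](O)[C@H](O)[C@H]1C)C(C)(C)CCC2 | intermediate
22 | (1S,2R,3S,4R)-1-hydroxy-4-[(3S)-3-hydroxy-3-methylpent-4-en-1-yl]-3,4,8,8-tetramethyl-1,2,3,4,5,6,7,8-octahydronaphthalen-2-yl acetate (halimane numbering 6S,7R,8S,9R,13S) | C=C[C@@](C)(O)CC[C@@]1(C)C2=C([C@H](O)[C@H](OC(C)=O)[C@H]1C)C(C)(C)CCC2 | target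

**Step count and risks**

Total step count: 15 (3 for the side-chain iodide, 12 in the main line). Longest linear sequence: 15 steps (1 to 22 through iodide 6); 12 steps counted from pulegone 7.

The three steps most likely to fail:

Step 12. The alkenylpalladium species may capture hydride before it cyclises (simple deiodination), or oxidative addition into the C–O bond of the triflate may compete with that into the C–I bond. The fallback separates the two events and closes ring A at the ketone oxidation level. It sets out from iodoenone 16, whose α-iodoenone C–I bond is more reactive and which carries no second leaving group. Reductive Heck cyclisation (Pd(OAc)2, PPh3, HCO2Na, Et4NCl, DMF, 80 °C) should give the bicyclic enone F3. Kinetic enolisation and triflation (KN(SiMe3)2, PhNTf2, THF, −78 °C) convert the bicyclic enone F3 into triflate 18, now isolated. Reduction with Pd(OAc)2, PPh3, HCO2H and Et3N then gives diene 19, where the route is rejoined.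

Step 5. Deprotonation may occur at the γ-positions of the isopropylidene unit instead of the hindered α′-methine, the alkylation may be slow, and facial selectivity may erode; proton transfer and γ-alkylation also threaten step 4. The fallback builds the quaternary centre by conjugate addition and enolate trapping instead of enolate alkylation of pulegone. It sets out from iodide 6. Zinc insertion (Zn dust, LiCl, THF, 25 °C) gives the alkylzinc iodide F1. Negishi coupling with commercial 2-iodocyclohex-2-en-1-one (Pd(OAc)2, SPhos, THF, 25 °C) gives the 2-alkylcyclohexenone F2. Copper-catalysed asymmetric conjugate addition of Me3Al (copper thiophene-2-carboxylate, CuO2CC4H3S, with the appropriate enantiomer of a BINOL-derived phosphoramidite ligand, Et2O, −30 °C) sets C8. Trapping of the aluminium enolate with MeLi and MeI (THF/DMPU), anti to the new C8 methyl, should deliver ketone 10, where the route is rejoined before step 7. Because C13 is already fixed, any shortfall in enantiocontrol would show up as a diastereomer to be removed.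

Step 15. Acylation of the allylic C6 hydroxyl may compete, bis-acylation may occur, or the acetyl group may migrate between the cis oxygens. The fallback replaces kinetic discrimination by tin-mediated differentiation. It sets out from triol 21. Bu2SnO (toluene, reflux, removal of water) gives the dibutylstannylene acetal F4 across O6 and O7. Acylation with AcCl at 0 °C should occur on the equatorial C7 oxygen, the usual site for stannylene acetals of cyclic cis-diols, and aqueous work-up gives 22.

Further compounds

F1 | step 5 | {(3S)-3-methyl-3-[(triethylsilyl)oxy]pent-4-en-1-yl}zinc iodide | C=C[C@@](C)(O[Si](CC)(CC)CC)CC[Zn]I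
F2 | step 5 | 2-{(3S)-3-methyl-3-[(triethylsilyl)oxy]pent-4-en-1-yl}cyclohex-2-en-1-one | C=C[C@@](C)(O[Si](CC)(CC)CC)CCC1=CCCCC1=O
F3 | step 12 | (3R,4R)-3,4,8,8-tetramethyl-4-{(3S)-3-methyl-3-[(triethylsilyl)oxy]pent-4-en-1-yl}-3,4,5,6,7,8-hexahydronaphthalen-1(2H)-one | C=C[C@@](C)(O[Si](CC)(CC)CC)CC[C@@]1(C)C2=C(C(=O)C[C@H]1C)C(C)(C)CCC2
F4 | step 15 | 6,7-O-dibutylstannylene acetal of triol 21 | C=C[C@@](C)(O)CC[C@@]1(C)C2=C([C@@H]3O[Sn](CCCC)(CCCC)O[C@@H]3[C@H]1C)C(C)(C)CCC2
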